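**Retrosynthetic overview**
1. Target ⇒ cleave the C9–O ester bond and three silyl ethers: a 2,3-trans dihydrobenzofuran-3-methanol plus O-silyl p-coumaric acid.
2. The trans alcohol ⇒ a 2,3-cis 3-vinyl-2-aryl-dihydrobenzofuran, by C=C cleavage, thermodynamic epimerisation of C3 at the aldehyde level, and reduction; C2 is not touched.
3. The 3-vinyl dihydrobenzofuran ⇒ one-flask [3+2] annulation of O-silyl vanillin with a ring-A (E)-3-arylallyl boronate: C2–C3 by catalytic asymmetric allylboration, then O1–C7a by palladium etherification. Ring C is the only ring formed; rings A and B are bought.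
4. Enabling feature (benzofuran locants; ring A = benzo ring, ring B = guaiacyl ring on C2, ring C = dihydrofuran, C9 = CH2O carbon on C3): C2 carries O1 and ring B, so C2–O1 is the C=O of vanillin. C3 is benzylic on ring A and carries the one-carbon branch C9, so C3/C9 are the γ/β carbons of an allyl boronate. C7a is ortho to C3a, so O1 ends five atoms from a C7a–OTf bond made from the phenol oxygen of the ring-A starting material.
5. The boronate ⇒ dihydroconiferyl alcohol by ortho-formylation, silylation, triflation, Wittig methylenation and cross-metathesis.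

Key step: step 7

Remark: the target is read as (2R,3S), which is 2,3-trans on ring C.
Assumption: the (R)-configured phosphoric acid is taken to give the (R)-carbinol, as with simple allyl pinacol boronates and aryl aldehydes; if the sense proves opposite, the (S)-acid is used.

**Step 1**
Reactants: 1 dihydroconiferyl alcohol [3-(4-hydroxy-3-methoxyphenyl)propan-1-ol]
Product: 2 2-hydroxy-5-(3-hydroxypropyl)-3-methoxybenzaldehyde
Conditions: MgCl2, Et3N, paraformaldehyde, MeCN, reflux; dilute HCl work-up
Reagents that add atoms: formaldehyde (as paraformaldehyde), C=O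
Why: Magnesium-phenoxide-directed ortho-formylation of a phenol, in which the benzylic alkoxide first formed is oxidised by a second formaldehyde (Oppenauer-type hydride transfer); the only free ortho position of 1 is the future C3a.

**Step 2**
Reactants: 2 2-hydroxy-5-(3-hydroxypropyl)-3-methoxybenzaldehyde
Product: 3 5-[3-(tert-butyldimethylsilyloxy)propyl]-2-hydroxy-3-methoxybenzaldehyde
Conditions: TBSCl (1.05 equiv), imidazole, CH2Cl2, 0 °C
Reagents that add atoms: tert-butyldimethylsilyl chloride, CC(C)(C)[Si](C)(C)Cl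
Why: Silylation should take the primary alcohol, because the phenol is tied up in a hydrogen bond to the formyl group and flanked by OMe.

**Step 3**
Reactants: 3 5-[3-(tert-butyldimethylsilyloxy)propyl]-2-hydroxy-3-methoxybenzaldehyde
Product: 4 4-[3-(tert-butyldimethylsilyloxy)propyl]-2-formyl-6-methoxyphenyl trifluoromethanesulfonate
Conditions: Tf2O, pyridine, CH2Cl2, −78 to 0 °C
Reagents that add atoms: trifluoromethanesulfonic anhydride, O=S(=O)(OS(=O)(=O)C(F)(F)F)C(F)(F)F
Why: O-Sulfonylation of the phenol turns the oxygen on the future C7a into a leaving group for palladium chemistry.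

**Step 4**
Reactants: 4 4-[3-(tert-butyldimethylsilyloxy)propyl]-2-formyl-6-methoxyphenyl trifluoromethanesulfonate
Product: 5 4-[3-(tert-butyldimethylsilyloxy)propyl]-2-methoxy-6-vinylphenyl trifluoromethanesulfonate
Conditions: Ph3PCH3Br, KN(SiMe3)2, THF, 0 °C; then 4, −78 °C to rt
Reagents that add atoms: methylenetriphenylphosphorane (made in the flask from methyltriphenylphosphonium bromide), C=P(c1ccccc1)(c1ccccc1)c1ccccc1
Why: Wittig methylenation of the aryl aldehyde; only a slight excess of the ylide at low temperature is used so that the triflate sulfur is not attacked.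

**Step 5**
Reactants: 5 4-[3-(tert-butyldimethylsilyloxy)propyl]-2-methoxy-6-vinylphenyl trifluoromethanesulfonate; 6 allylboronic acid pinacol ester (2-allyl-4,4,5,5-tetramethyl-1,3,2-dioxaborolane)
Product: 7 4-[3-(tert-butyldimethylsilyloxy)propyl]-2-methoxy-6-[(E)-3-(4,4,5,5-tetramethyl-1,3,2-dioxaborolan-2-yl)prop-1-enyl]phenyl trifluoromethanesulfonate
Conditions: second-generation Grubbs catalyst RuCl2(=CHPh)(H2IMes)(PCy3) (5 mol %), 6 (3 equiv), CH2Cl2, 40 °C
Reagents that add atoms: none
Why: Olefin cross-metathesis of a styrene with an allyl boronate, driven by loss of ethylene and expected to favour the E isomer on steric grounds.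

**Step 6**
Reactants: 8 vanillin (4-hydroxy-3-methoxybenzaldehyde)
Product: 9 3-methoxy-4-(triisopropylsilyloxy)benzaldehyde
Conditions: TIPSCl, imidazole, DMF, rt
Reagents that add atoms: chlorotriisopropylsilane, CC(C)[Si](Cl)(C(C)C)C(C)C
Why: Silylation of the phenol; the triisopropylsilyl ether is chosen because it should survive the phosphate base of step 7 and the amine base of step 8.

**Step 7**
Reactants: 7 4-[3-(tert-butyldimethylsilyloxy)propyl]-2-methoxy-6-[(E)-3-(4,4,5,5-tetramethyl-1,3,2-dioxaborolan-2-yl)prop-1-enyl]phenyl trifluoromethanesulfonate; 9 3-methoxy-4-(triisopropylsilyloxy)benzaldehyde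
Product: 11 (2R,3S)-5-[3-(tert-butyldimethylsilyloxy)propyl]-7-methoxy-2-[3-methoxy-4-(triisopropylsilyloxy)phenyl]-3-vinyl-2,3-dihydrobenzofuran (2,3-cis), via homoallylic pinacol borate 10 (not isolated)
Conditions: (R)-3,3'-bis(2,4,6-triisopropylphenyl)-1,1'-binaphthyl-2,2'-diyl hydrogen phosphate (5 mol %), 9 (1.2 equiv), 4 Å molecular sieves, toluene, −20 °C to rt; then, in the same flask, Pd2(dba)3 (2.5 mol %), t-BuXPhos (6 mol %), K3PO4 (3 equiv), 80 °C
Reagents that add atoms: none
Why: Proposed new method: a one-flask [3+2] annulation in which (i) the chiral phosphoric acid, hydrogen-bonded to a boronate oxygen, catalyses γ-selective allyl transfer from 7 to aldehyde 9 through a six-membered Zimmerman–Traxler chair (C2–C3), and (ii) the pinacol borate 10 so formed is opened by phosphate and hands its alkoxide to the aryl–palladium triflate generated by oxidative addition of zerovalent palladium into C7a–OTf, C–O reductive elimination then forming O1–C7a; the closest known reaction types are the Brønsted-acid-catalysed allyl- and crotylboration of aryl aldehydes with pinacol boronates and the Buchwald–Hartwig intramolecular etherification of 2-(2-haloaryl)ethanols to 2,3-dihydrobenzofurans, and what is new is their merger through a boron-bound alkoxide and the use of an aryl triflate. Ring C is closed in a 5-exo sense at C7a, by reductive elimination from a six-membered oxapalladacycle (Pd, C7a, C3a, C3, C2, O1). C2 is controlled by the catalyst, and C3 is set relative to C2 by the E geometry of 7 in the chair (anti adduct, hence the 2,3-cis ring); C3 is corrected in step 8, so any Z isomer in 7 converges as well. The step needs γ- over α-attack (inherent to the closed transition state), no palladium reaction at the allyl C–B bond (palladium is added only after 7 is consumed, 9 being in excess), and C–O reductive elimination in preference to β-hydride elimination of the secondary alkoxide (bulky di-tert-butyl biaryl phosphine, with a weak insoluble base that should also spare the triflate). No bond to C2 is made or broken in the ring closure, so its configuration should be retained.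

**Step 8**
Reactants: 11 (2R,3S)-5-[3-(tert-butyldimethylsilyloxy)propyl]-7-methoxy-2-[3-methoxy-4-(triisopropylsilyloxy)phenyl]-3-vinyl-2,3-dihydrobenzofuran
Product: 15 [(2R,3S)-5-[3-(tert-butyldimethylsilyloxy)propyl]-7-methoxy-2-[3-methoxy-4-(triisopropylsilyloxy)phenyl]-2,3-dihydrobenzofuran-3-yl]methanol (2,3-trans), via ozonide 12 (not isolated), via cis-aldehyde 13 (not isolated), via trans-aldehyde 14 (not isolated)
Conditions: O3 (Sudan Red 7B as end-point indicator), CH2Cl2, −78 °C; PPh3, −78 °C to rt; DBU (0.2 equiv), rt, argon; then MeOH, NaBH4, 0 °C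
Reagents that add atoms: ozone, [O-][O+]=O
Why: Ozonolysis (Criegee mechanism) of the only alkene gives the α-aryl aldehyde, which DBU should equilibrate at C3 to the more stable 2,3-trans isomer before borohydride reduction; C2 should stay intact because its ring C–O bond lies orthogonal to the enolate π system, so β-elimination is stereoelectronically disfavoured.

**Step 9**
Reactants: 16 p-coumaric acid [(E)-3-(4-hydroxyphenyl)acrylic acid]
Product: 18 (E)-3-[4-(tert-butyldimethylsilyloxy)phenyl]acrylic acid, via bis-silylated coumarate 17 (not isolated)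
Conditions: TBSCl (2.5 equiv), imidazole, DMF, rt; then K2CO3, THF/MeOH/H2O, rt; citric acid work-up
Reagents that add atoms: tert-butyldimethylsilyl chloride, CC(C)(C)[Si](C)(C)Cl
Why: Exhaustive silylation followed by selective solvolysis of the much more labile silyl ester should leave the phenol protected and the acid free.

**Step 10**
Reactants: 15 [(2R,3S)-5-[3-(tert-butyldimethylsilyloxy)propyl]-7-methoxy-2-[3-methoxy-4-(triisopropylsilyloxy)phenyl]-2,3-dihydrobenzofuran-3-yl]methanol; 18 (E)-3-[4-(tert-butyldimethylsilyloxy)phenyl]acrylic acid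
Product: 19 [(2R,3S)-5-[3-(tert-butyldimethylsilyloxy)propyl]-7-methoxy-2-[3-methoxy-4-(triisopropylsilyloxy)phenyl]-2,3-dihydrobenzofuran-3-yl]methyl (E)-3-[4-(tert-butyldimethylsilyloxy)phenyl]acrylate
Conditions: EDC·HCl, DMAP, CH2Cl2, 0 °C to rt
Reagents that add atoms: none
Why: Steglich esterification of the only free hydroxyl group (C9–OH); no stereocentre is involved.

**Step 11**
Reactants: 19 [(2R,3S)-5-[3-(tert-butyldimethylsilyloxy)propyl]-7-methoxy-2-[3-methoxy-4-(triisopropylsilyloxy)phenyl]-2,3-dihydrobenzofuran-3-yl]methyl (E)-3-[4-(tert-butyldimethylsilyloxy)phenyl]acrylate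
Product: 20 [(2R,3S)-2-(4-hydroxy-3-methoxyphenyl)-5-(3-hydroxypropyl)-7-methoxy-2,3-dihydrobenzofuran-3-yl]methyl (E)-3-(4-hydroxyphenyl)acrylate (CNP0202924.1)
Conditions: TBAF, AcOH, THF, 0 °C to rt
Reagents that add atoms: none
Why: Fluoride-mediated cleavage of the two aryl silyl ethers and the primary alkyl silyl ether; the acetic acid buffer should keep the phenols protonated and so protect the cinnamate ester and the benzylic C2–O1 bond.

**Compound list**
1 | dihydroconiferyl alcohol, 3-(4-hydroxy-3-methoxyphenyl)propan-1-ol | COc1cc(CCCO)ccc1O | starting material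
2 | 2-hydroxy-5-(3-hydroxypropyl)-3-methoxybenzaldehyde | COc1cc(CCCO)cc(C=O)c1O | intermediate
3 | 5-[3-(tert-butyldimethylsilyloxy)propyl]-2-hydroxy-3-methoxybenzaldehyde | COc1cc(CCCO[Si](C)(C)C(C)(C)C)cc(C=O)c1O | intermediate
4 | 4-[3-(tert-butyldimethylsilyloxy)propyl]-2-formyl-6-methoxyphenyl trifluoromethanesulfonate | COc1cc(CCCO[Si](C)(C)C(C)(C)C)cc(C=O)c1OS(=O)(=O)C(F)(F)F | intermediate
5 | 4-[3-(tert-butyldimethylsilyloxy)propyl]-2-methoxy-6-vinylphenyl trifluoromethanesulfonate | COc1cc(CCCO[Si](C)(C)C(C)(C)C)cc(C=C)c1OS(=O)(=O)C(F)(F)F | intermediate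
6 | allylboronic acid pinacol ester | C=CCB1OC(C)(C)C(C)(C)O1 | starting material
7 | 4-[3-(tert-butyldimethylsilyloxy)propyl]-2-methoxy-6-[(E)-3-(4,4,5,5-tetramethyl-1,3,2-dioxaborolan-2-yl)prop-1-enyl]phenyl trifluoromethanesulfonate | COc1cc(CCCO[Si](C)(C)C(C)(C)C)cc(/C=C/CB2OC(C)(C)C(C)(C)O2)c1OS(=O)(=O)C(F)(F)F | intermediate
8 | vanillin | COc1cc(C=O)ccc1O | starting material
9 | 3-methoxy-4-(triisopropylsilyloxy)benzaldehyde | COc1cc(C=O)ccc1O[Si](C(C)C)(C(C)C)C(C)C | intermediate
10 | 2-{[(1R,2S)-2-{5-[3-(tert-butyldimethylsilyloxy)propyl]-3-methoxy-2-(trifluoromethanesulfonyloxy)phenyl}-1-[3-methoxy-4-(triisopropylsilyloxy)phenyl]but-3-en-1-yl]oxy}-4,4,5,5-tetramethyl-1,3,2-dioxaborolane (anti) | COc1cc([C@H](OB2OC(C)(C)C(C)(C)O2)[C@@H](C=C)c2cc(CCCO[Si](C)(C)C(C)(C)C)cc(OC)c2OS(=O)(=O)C(F)(F)F)ccc1O[Si](C(C)C)(C(C)C)C(C)C | intermediate (not isolated)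
11 | (2R,3S)-5-[3-(tert-butyldimethylsilyloxy)propyl]-7-methoxy-2-[3-methoxy-4-(triisopropylsilyloxy)phenyl]-3-vinyl-2,3-dihydrobenzofuran (2,3-cis) | COc1cc([C@@H]2Oc3c(OC)cc(CCCO[Si](C)(C)C(C)(C)C)cc3[C@@H]2C=C)ccc1O[Si](C(C)C)(C(C)C)C(C)C | intermediate
12 | (2R,3S)-5-[3-(tert-butyldimethylsilyloxy)propyl]-7-methoxy-2-[3-methoxy-4-(triisopropylsilyloxy)phenyl]-3-(1,2,4-trioxolan-3-yl)-2,3-dihydrobenzofuran (ozonide, both epimers at the trioxolane carbon) | COc1cc([C@@H]2Oc3c(OC)cc(CCCO[Si](C)(C)C(C)(C)C)cc3[C@@H]2C2OOCO2)ccc1O[Si](C(C)C)(C(C)C)C(C)C | intermediate (not isolated)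
13 | (2R,3S)-5-[3-(tert-butyldimethylsilyloxy)propyl]-7-methoxy-2-[3-methoxy-4-(triisopropylsilyloxy)phenyl]-2,3-dihydrobenzofuran-3-carbaldehyde (2,3-cis) | COc1cc([C@@H]2Oc3c(OC)cc(CCCO[Si](C)(C)C(C)(C)C)cc3[C@@H]2C=O)ccc1O[Si](C(C)C)(C(C)C)C(C)C | intermediate (not isolated)
14 | (2R,3R)-5-[3-(tert-butyldimethylsilyloxy)propyl]-7-methoxy-2-[3-methoxy-4-(triisopropylsilyloxy)phenyl]-2,3-dihydrobenzofuran-3-carbaldehyde (2,3-trans) | COc1cc([C@@H]2Oc3c(OC)cc(CCCO[Si](C)(C)C(C)(C)C)cc3[C@H]2C=O)ccc1O[Si](C(C)C)(C(C)C)C(C)C | intermediate (not isolated)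
15 | [(2R,3S)-5-[3-(tert-butyldimethylsilyloxy)propyl]-7-methoxy-2-[3-methoxy-4-(triisopropylsilyloxy)phenyl]-2,3-dihydrobenzofuran-3-yl]methanol (2,3-trans) | COc1cc([C@@H]2Oc3c(OC)cc(CCCO[Si](C)(C)C(C)(C)C)cc3[C@H]2CO)ccc1O[Si](C(C)C)(C(C)C)C(C)C | intermediate
16 | p-coumaric acid | O=C(O)/C=C/c1ccc(O)cc1 | starting material
17 | tert-butyldimethylsilyl (E)-3-[4-(tert-butyldimethylsilyloxy)phenyl]acrylate | CC(C)(C)[Si](C)(C)OC(=O)/C=C/c1ccc(O[Si](C)(C)C(C)(C)C)cc1 | intermediate (not isolated)
18 | (E)-3-[4-(tert-butyldimethylsilyloxy)phenyl]acrylic acid | O=C(O)/C=C/c1ccc(O[Si](C)(C)C(C)(C)C)cc1 | intermediate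
19 | [(2R,3S)-5-[3-(tert-butyldimethylsilyloxy)propyl]-7-methoxy-2-[3-methoxy-4-(triisopropylsilyloxy)phenyl]-2,3-dihydrobenzofuran-3-yl]methyl (E)-3-[4-(tert-butyldimethylsilyloxy)phenyl]acrylate | COc1cc([C@@H]2Oc3c(OC)cc(CCCO[Si](C)(C)C(C)(C)C)cc3[C@H]2COC(=O)/C=C/c2ccc(O[Si](C)(C)C(C)(C)C)cc2)ccc1O[Si](C(C)C)(C(C)C)C(C)C | intermediate
20 | [(2R,3S)-2-(4-hydroxy-3-methoxyphenyl)-5-(3-hydroxypropyl)-7-methoxy-2,3-dihydrobenzofuran-3-yl]methyl (E)-3-(4-hydroxyphenyl)acrylate | COc1cc([C@@H]2Oc3c(OC)cc(CCCO)cc3[C@H]2COC(=O)/C=C/c2ccc(O)cc2)ccc1O | target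

Total step count: 11. Longest linear sequence: 9 steps (steps 1, 2, 3, 4, 5, 7, 8, 10, 11).

**Steps most likely to fail**

Step 7 (proposed new method). The allyl transfer from the hindered γ-aryl boronate may be slow or poorly enantioselective. The boron-bound alkoxide may not pass to palladium. The triflate may suffer S–O cleavage, or the palladium alkoxide may undergo β-hydride elimination in the crude mixture. The fallback gives up the single-flask annulation and makes the two bonds in two separate, individually known operations. It sets out from 7 and 9. After the acid-catalysed allylboration, borate 10 is hydrolysed on aqueous work-up, and the free anti alcohol (1R,2S)-2-{5-[3-(tert-butyldimethylsilyloxy)propyl]-3-methoxy-2-(trifluoromethanesulfonyloxy)phenyl}-1-[3-methoxy-4-(triisopropylsilyloxy)phenyl]but-3-en-1-ol F1 is isolated and purified, so that boron species, acid and minor stereoisomers are removed. F1 is then cyclised in a separate Buchwald–Hartwig etherification (Pd(OAc)2, t-BuXPhos, Cs2CO3, toluene, 70 °C). This returns to the route at 11.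

Step 8. Ozone may over-oxidise the electron-rich rings, the cis-to-trans equilibration of the aldehyde may be incomplete, or the enolate may autoxidise towards the benzofuran. The fallback moves the epimerisation to the ester oxidation level, where it is precedented for cis-2-aryl-2,3-dihydrobenzofuran-3-carboxylates. It sets out from 11. Ozonolysis with PPh3 work-up is stopped at crude cis-aldehyde 13. Pinnick oxidation (NaClO2, NaH2PO4, 2-methyl-2-butene, t-BuOH/H2O) should give the cis acid (2R,3S)-5-[3-(tert-butyldimethylsilyloxy)propyl]-7-methoxy-2-[3-methoxy-4-(triisopropylsilyloxy)phenyl]-2,3-dihydrobenzofuran-3-carboxylic acid F2. Me3SiCHN2 in MeOH/toluene should give its methyl ester F3. Catalytic NaOMe in MeOH/THF at 0 °C should epimerise C3 to the trans methyl ester (2R,3R) F4. Reduction with i-Bu2AlH in CH2Cl2 at −78 °C returns to the route at 15.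

Step 5. The allyl boronate may homodimerise in preference to crossing with the ortho-substituted styrene, and ruthenium hydrides may move the double bond or erode the E geometry. The fallback builds the allyl boronate without metathesis. It sets out from aldehyde 4. Boron–Wittig olefination with bis(pinacolato)borylmethane and lithium 2,2,6,6-tetramethylpiperidide in THF at −78 °C should give the styryl boronate 4-[3-(tert-butyldimethylsilyloxy)propyl]-2-methoxy-6-[(E)-2-(4,4,5,5-tetramethyl-1,3,2-dioxaborolan-2-yl)vinyl]phenyl trifluoromethanesulfonate F5. Matteson homologation with LiCH2Cl (from BrCH2Cl and n-BuLi in THF at −78 °C) inserts the CH2 group between carbon and boron. This returns to the route at 7.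

**Further compounds**
F1 | step 7 | (1R,2S)-2-{5-[3-(tert-butyldimethylsilyloxy)propyl]-3-methoxy-2-(trifluoromethanesulfonyloxy)phenyl}-1-[3-methoxy-4-(triisopropylsilyloxy)phenyl]but-3-en-1-ol | COc1cc([C@H](O)[C@@H](C=C)c2cc(CCCO[Si](C)(C)C(C)(C)C)cc(OC)c2OS(=O)(=O)C(F)(F)F)ccc1O[Si](C(C)C)(C(C)C)C(C)C
F2 | step 8 | (2R,3S)-5-[3-(tert-butyldimethylsilyloxy)propyl]-7-methoxy-2-[3-methoxy-4-(triisopropylsilyloxy)phenyl]-2,3-dihydrobenzofuran-3-carboxylic acid (2,3-cis) | COc1cc([C@@H]2Oc3c(OC)cc(CCCO[Si](C)(C)C(C)(C)C)cc3[C@@H]2C(=O)O)ccc1O[Si](C(C)C)(C(C)C)C(C)C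
F3 | step 8 | methyl (2R,3S)-5-[3-(tert-butyldimethylsilyloxy)propyl]-7-methoxy-2-[3-methoxy-4-(triisopropylsilyloxy)phenyl]-2,3-dihydrobenzofuran-3-carboxylate (2,3-cis) | COc1cc([C@@H]2Oc3c(OC)cc(CCCO[Si](C)(C)C(C)(C)C)cc3[C@@H]2C(=O)OC)ccc1O[Si](C(C)C)(C(C)C)C(C)C
F4 | step 8 | methyl (2R,3R)-5-[3-(tert-butyldimethylsilyloxy)propyl]-7-methoxy-2-[3-methoxy-4-(triisopropylsilyloxy)phenyl]-2,3-dihydrobenzofuran-3-carboxylate (2,3-trans) | COc1cc([C@@H]2Oc3c(OC)cc(CCCO[Si](C)(C)C(C)(C)C)cc3[C@H]2C(=O)OC)ccc1O[Si](C(C)C)(C(C)C)C(C)C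
F5 | step 5 | 4-[3-(tert-butyldimethylsilyloxy)propyl]-2-methoxy-6-[(E)-2-(4,4,5,5-tetramethyl-1,3,2-dioxaborolan-2-yl)vinyl]phenyl trifluoromethanesulfonate | COc1cc(CCCO[Si](C)(C)C(C)(C)C)cc(/C=C/B2OC(C)(C)C(C)(C)O2)c1OS(=O)(=O)C(F)(F)F
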